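The 36-membered lactone (C1 lactone carbonyl, C2–C11 pentaene, C35 isopropyl carbinol) is closed last at C15–C16 by a boron aldol of an open keto-aldehyde held together only by the C1–O–C35 ester: the C17 methyl ketone (C16 is its methyl) adds to the C15 aldehyde. The step exploits the oxygenated C15/C17/C19 triad of the macrocycle: the C19 p-methoxybenzyl ether directs 1,5-anti attack (C15) and in-flask borohydride reduction of the boron aldolate gives the 15,17-syn diol, so ring and two stereocentres arise in one operation. The precursor carries C21/C27 as dimethyl ketals and comes from an epoxide/dithiane-built C16–C35 chain and a C3–C15 tetraenal.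

Key step: step 27

Remark: locants C1–C35 follow the macrolactone in every intermediate; the target is made as the open 21,27-diketo form drawn, which may equilibrate with six-membered hemiketals in solution; 1,5-dichloropentane-2,4-dione, 2-(diethoxyphosphoryl)propanoic acid and the pentane solution of (−)-Ipc2B(allyl) are taken as catalogue items.

**C27–C35 unit**

Step 1
Reactants: 1 rac-2-(propan-2-yl)oxirane
Product: 2 (2S)-2-(propan-2-yl)oxirane
Conditions: (S,S)-(salen)Co(OAc) (0.5 mol%, trivalent cobalt), H2O (0.55 equiv), neat, 0 °C → rt; distillation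
Reagents that add atoms: none
Why: Jacobsen hydrolytic kinetic resolution: the (S,S)-catalyst hydrates the (R)-epoxide faster, so the remaining (S)-epoxide supplies C35 (35R after ring opening, by change of CIP ranks only).

Step 2
Reactants: 3 8-bromooct-1-ene; 2 (2S)-2-(propan-2-yl)oxirane
Product: 5 (3R)-2-methyldodec-11-en-3-ol, via oct-7-en-1-ylmagnesium bromide 4 (not isolated)
Conditions: Mg, THF, 40 °C; then 2, CuI (10 mol%), THF, −30 → 0 °C; aq. NH4Cl
Reagents that add atoms: none
Why: The Grignard reagent forms without cyclisation of the long alkenyl tether, and the copper-catalysed Grignard opening attacks the epoxide CH2 (SN2), so the carbinol centre is untouched.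

Step 3
Reactants: 5 (3R)-2-methyldodec-11-en-3-ol
Product: 7 (9R)-9-hydroxy-10-methylundecanal, via secondary ozonide 6 (not isolated)
Conditions: O3, CH2Cl2, −78 °C; then PPh3, −78 °C → rt
Reagents that add atoms: ozone, [O-][O+]=O
Why: Ozonolysis of the terminal alkene gives the secondary ozonide, which PPh3 reduces to the aldehyde (future C27); the free secondary carbinol is inert.

Step 4
Reactants: 7 (9R)-9-hydroxy-10-methylundecanal; 8 propane-1,3-dithiol
Product: 9 (3R)-10-(1,3-dithian-2-yl)-2-methyldecan-3-ol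
Conditions: BF3·OEt2 (0.2 equiv), CH2Cl2, 0 °C → rt
Reagents that add atoms: none
Why: Lewis-acid-catalysed dithioacetalisation masks C27 as the 1,3-dithiane needed for the later umpolung; the remote hydroxyl and its stereocentre are untouched.

**C22–C26 linchpin**

Step 5
Reactants: 10 1,5-dichloropentane-2,4-dione
Product: 11 (2S,4S)-1,5-dichloropentane-2,4-diol
Conditions: H2 (85 atm), [RuCl2((R)-BINAP)]2·NEt3 (cat.), MeOH, 100 °C
Reagents that add atoms: none
Why: Noyori hydrogenation of the 1,3-diketone under catalyst control sets both carbinols and gives the C2-symmetric anti-diol (future C23 and C25).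

Step 6
Reactants: 11 (2S,4S)-1,5-dichloropentane-2,4-diol
Product: 12 (2S,4S)-1,2:4,5-diepoxypentane
Conditions: KOH (powder), Et2O, rt
Reagents that add atoms: none
Why: Twofold intramolecular Williamson closure onto the CH2Cl carbons leaves both stereocentres untouched.

Step 7
Reactants: 9 (3R)-10-(1,3-dithian-2-yl)-2-methyldecan-3-ol; 12 (2S,4S)-1,2:4,5-diepoxypentane
Product: 14 C22–C35 epoxy diol, via dilithiated dithiane 13 (not isolated)
Conditions: 9, t-BuLi (2.1 equiv), THF/HMPA (10:1), −78 °C; cannulated into 12 (3 equiv), THF, −78 → −40 °C; aq. NH4Cl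
Reagents that add atoms: none
Why: Dithiane-anion opening of one (equivalent) terminus of the C2-symmetric diepoxide at its CH2 carbon forms C26–C27 and frees O25; excess diepoxide suppresses double opening.

**C16–C21 unit**

Step 8
Reactants: 15 (R)-epichlorohydrin; 16 isopropenylmagnesium bromide
Product: 18 (2R)-2-(2-methylprop-2-en-1-yl)oxirane, via chlorohydrin 17 (not isolated)
Conditions: 16, CuI (10 mol%), THF, −40 → −20 °C; aq. NH4Cl; crude 17, NaOH (powder), Et2O, rt
Reagents that add atoms: none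
Why: Copper-catalysed Grignard opening at the epoxide CH2 followed by Williamson closure onto the chloride transposes the epoxide with the C19 centre untouched.

Step 9
Reactants: 18 (2R)-2-(2-methylprop-2-en-1-yl)oxirane; 19 1,3-dithiane
Product: 21 (2R)-1-(1,3-dithian-2-yl)-4-methylpent-4-en-2-ol, via 2-lithio-1,3-dithiane 20 (not isolated)
Conditions: 19, n-BuLi, THF, −30 °C; then 18, −30 → 0 °C; aq. NH4Cl
Reagents that add atoms: none
Why: Corey–Seebach epoxide opening at the terminal CH2 forms C20–C21; C19 comes from the epoxide.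

Step 10
Reactants: 21 (2R)-1-(1,3-dithian-2-yl)-4-methylpent-4-en-2-ol
Product: 22 2-[(2R)-2-[(4-methoxyphenyl)methoxy]-4-methylpent-4-en-1-yl]-1,3-dithiane
Conditions: NaH, PMBCl, Bu4NI (cat.), THF/DMF, 0 °C → rt
Reagents that add atoms: 4-methoxybenzyl chloride, COc1ccc(CCl)cc1
Why: Williamson etherification installs at O19 the alkyl ether that later steers the 1,5-anti aldol.

**Assembly of the C16–C35 chain**

Step 11
Reactants: 22 PMB-protected C16–C21 dithiane; 14 C22–C35 epoxy diol
Product: 24 C16–C35 bis-dithiane triol, via lithiated dithiane 23 (not isolated)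
Conditions: 22, t-BuLi, THF/HMPA (10:1), −78 °C; then 14 (pre-treated with n-BuLi, 2.0 equiv, THF, −78 °C), −78 → −25 °C; aq. NH4Cl
Reagents that add atoms: none
Why: Dithiane–epoxide fragment union: the 2-lithio-2-alkyldithiane opens the terminal epoxide at C22 (SN2), so C23 keeps the diepoxide configuration and C23/C25 are anti.

Step 12
Reactants: 24 C16–C35 bis-dithiane triol
Product: 25 23,25-acetonide of 24
Conditions: 2,2-dimethoxypropane, PPTS (cat.), CH2Cl2, rt; wet work-up
Reagents that add atoms: 2,2-dimethoxypropane, COC(C)(C)OC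
Why: Thermodynamic acetonide formation engages only the 1,3-diol; a mixed ketal at the isolated O35 does not survive work-up.

Step 13
Reactants: 25 23,25-acetonide bis-dithiane
Product: 26 21,21,27,27-tetramethoxy compound (bis-dimethyl ketal)
Conditions: PhI(OCOCF3)2 (3.5 equiv), MeOH/CH2Cl2 (4:1), NaHCO3 (solid), −20 → 0 °C
Reagents that add atoms: methanol, CO
Why: Hypervalent-iodine oxidative dithiane-to-ketal exchange: S-activation and methanol capture give the dimethyl ketals directly, so C21 and C27 stay masked against later enolisation.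

Step 14
Reactants: 26 bis-dimethyl ketal
Product: 27 C16–C35 methyl ketone (C17 ketone, free O35–H)
Conditions: OsO4 (2 mol%), NaIO4 (4 equiv), 2,6-lutidine, dioxane/H2O (3:1), rt
Reagents that add atoms: osmium tetroxide, O=[Os](=O)(=O)=O; sodium periodate, [Na+].[O-]I(=O)(=O)=O
Why: Lemieux–Johnson cleavage of the only alkene unveils the C17 methyl ketone (C16 is its methyl) under buffered conditions that spare the ketals and the PMB ether.

Step 15
Reactants: 27 C16–C35 methyl ketone; 28 2-(diethoxyphosphoryl)propanoic acid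
Product: 29 O35 2-(diethoxyphosphoryl)propanoate of 27
Conditions: DCC, DMAP (cat.), CH2Cl2, 0 °C → rt
Reagents that add atoms: none
Why: Steglich esterification of the single free (hindered) hydroxyl installs C1/C2 as a Horner–Wadsworth–Emmons reagent; the epimeric phosphonate carbon is lost later.

**C3–C8 phosphonate**

Step 16
Reactants: 30 ethyl sorbate
Product: 31 ethyl (2E,4E)-6-bromohexa-2,4-dienoate
Conditions: NBS, (PhCO2)2 (cat.), PhCF3, reflux
Reagents that add atoms: N-bromosuccinimide, O=C1CCC(=O)N1Br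
Why: Wohl–Ziegler bromination: the dienyl radical is brominated at the terminal carbon, which keeps the conjugated dienoate.

Step 17
Reactants: 31 ethyl (2E,4E)-6-bromohexa-2,4-dienoate
Product: 32 ethyl (2E,4E)-6-(diethoxyphosphoryl)hexa-2,4-dienoate
Conditions: P(OEt)3, neat, 130 °C
Reagents that add atoms: triethyl phosphite, CCOP(OCC)OCC
Why: Michaelis–Arbuzov reaction of the allylic bromide.

**C3–C15 tetraenal**

Step 18
Reactants: 33 3-[(tert-butyldimethylsilyl)oxy]propanal
Product: 34 (3S)-1-[(tert-butyldimethylsilyl)oxy]hex-5-en-3-ol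
Conditions: (−)-Ipc2B(allyl) (from (+)-α-pinene, 1 M in pentane), Et2O, −78 °C; then NaOH, H2O2
Reagents that add atoms: (−)-B-allyldiisopinocampheylborane, C=CCB([C@@H]1C[C@@H]2C[C@H]([C@H]1C)C2(C)C)[C@@H]1C[C@@H]2C[C@H]([C@H]1C)C2(C)C
Why: Brown allylation through a chair Zimmerman–Traxler transition state; the isopinocampheyl ligands direct si-face attack and set C13 as S.

Step 19
Reactants: 34 (3S)-1-[(tert-butyldimethylsilyl)oxy]hex-5-en-3-ol
Product: 35 (4S)-4,6-bis[(tert-butyldimethylsilyl)oxy]hex-1-ene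
Conditions: TBSCl, imidazole, DMF, rt
Reagents that add atoms: tert-butyldimethylsilyl chloride, CC(C)(C)[Si](C)(C)Cl
Why: Standard silylation of the secondary alcohol.

Step 20
Reactants: 35 (4S)-4,6-bis[(tert-butyldimethylsilyl)oxy]hex-1-ene; 36 (E)-crotonaldehyde
Product: 37 (2E,5S)-5,7-bis[(tert-butyldimethylsilyl)oxy]hept-2-enal
Conditions: 36 (5 equiv), second-generation Hoveyda–Grubbs catalyst (3 mol%), CH2Cl2, 40 °C
Reagents that add atoms: none
Why: Olefin cross-metathesis of a reactive terminal alkene with an electron-poor partner is E-selective and releases propene.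

Step 21
Reactants: 37 (2E,5S)-5,7-bis[(tert-butyldimethylsilyl)oxy]hept-2-enal; 32 ethyl (2E,4E)-6-(diethoxyphosphoryl)hexa-2,4-dienoate
Product: 38 ethyl (2E,4E,6E,8E,11S)-11,13-bis[(tert-butyldimethylsilyl)oxy]trideca-2,4,6,8-tetraenoate
Conditions: 32, LiN(SiMe3)2, THF, −78 °C; then 37, −78 → 0 °C; dark
Reagents that add atoms: none
Why: Vinylogous Horner–Wadsworth–Emmons olefination of a stabilised phosphonate anion forms the C8=C9 alkene with E geometry.

Step 22
Reactants: 38 bis-silyl tetraenoate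
Product: 39 ethyl (2E,4E,6E,8E,11S)-11-[(tert-butyldimethylsilyl)oxy]-13-hydroxytrideca-2,4,6,8-tetraenoate
Conditions: HF·pyridine, pyridine, THF, 0 °C
Reagents that add atoms: none
Why: Sterically controlled desilylation: the primary silyl ether is cleaved well before the secondary one.

Step 23
Reactants: 39 hydroxy tetraenoate
Product: 40 (2E,4E,6E,8E,11S)-11-[(tert-butyldimethylsilyl)oxy]trideca-2,4,6,8-tetraene-1,13-diol
Conditions: i-Bu2AlH (3.5 equiv), CH2Cl2, −78 °C; aq. potassium sodium tartrate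
Reagents that add atoms: none
Why: 1,2-Reduction of the conjugated ester to the allylic alcohol by an aluminium hydride leaves the polyene intact.

Step 24
Reactants: 40 tetraene diol
Product: 41 (2E,4E,6E,8E,11S)-11-[(tert-butyldimethylsilyl)oxy]-13-hydroxytrideca-2,4,6,8-tetraenal
Conditions: MnO2 (activated, excess), CH2Cl2, rt, dark
Reagents that add atoms: none
Why: MnO2 oxidises only the allylic (polyenylic) alcohol, so the saturated C15 hydroxyl remains.

**Union and endgame**

Step 25
Reactants: 29 O35 phosphonopropanoate; 41 hydroxy tetraenal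
Product: 42 seco hydroxy ketone (C1–O35 ester, C2–C11 pentaene, free O15–H, C17 methyl ketone)
Conditions: LiCl, DBU, MeCN/THF, 0 °C → rt, dark
Reagents that add atoms: none
Why: Horner–Wadsworth–Emmons olefination under Masamune–Roush conditions: the α-methyl phosphonate and the conjugated aldehyde give the (E)-trisubstituted C2=C3 alkene, and the mild amine base does not enolise the methyl ketone.

Step 26
Reactants: 42 seco hydroxy ketone
Product: 43 seco keto aldehyde (C15 aldehyde, C17 methyl ketone)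
Conditions: Dess–Martin periodinane, NaHCO3, CH2Cl2, 0 °C → rt, dark
Reagents that add atoms: none
Why: Buffered Dess–Martin oxidation of the only free (primary) alcohol to the β-silyloxy aldehyde without epimerisation or ketal loss.

Step 27
Reactants: 43 seco keto aldehyde
Product: 46 macrocyclic 15,17-syn-diol, via enol dicyclohexylborinate 44 (not isolated), via macrocyclic boron aldolate 45 (not isolated)
Conditions: Cy2BCl (4 equiv), Et3N (5 equiv), Et2O, −78 °C, 43 added slowly (final ca. 1 mM), then −25 °C; LiBH4, THF, −78 °C; pH 7 buffer, MeOH, H2O2, 0 °C; dark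
Reagents that add atoms: none
Why: Cy2BCl/Et3N enolises the C17 methyl ketone at the methyl carbon C16, enol borinate 44 adds to the C15 aldehyde through a boron-bridged six-membered transition state to give the ring-closed aldolate 45, and LiBH4 then reduces the boron-chelated C17 carbonyl. The closest known reaction types are the 1,5-anti boron aldol of β-alkoxy methyl ketones, the aldol macrocyclisation of seco keto-aldehydes and the one-pot boron aldol/LiBH4 syn-reduction. The 36-membered lactone ring is closed by end-to-end intramolecular carbonyl addition (C16 onto the C15 aldehyde, formally exo-trig) under pseudo-high dilution. C15 is controlled by the C19 p-methoxybenzyl ether (1,5-anti induction in the boat transition state; the C13 silyl ether exerts only a weak bias), and C17 by the C15 boron aldolate, whose chelate is attacked by external hydride to give the 15,17-syn diol. The step needs ring closure to win over oligomerisation (slow addition), enolisation of the methyl ketone alone (C21 and C27 are ketals and the ester is not enolised by this reagent), and survival of the pentaene ester toward LiBH4 (−78 °C).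

Step 28
Reactants: 46 macrocyclic 15,17-syn-diol
Product: 47 macrocyclic 15,17,19-triol
Conditions: DDQ (1.3 equiv), CH2Cl2/pH 7 buffer (10:1), 0 °C, dark
Reagents that add atoms: none
Why: Oxidative p-methoxybenzyl ether cleavage: the electron-rich anisyl ether should be oxidised faster than the ester-conjugated pentaene, and any 17,19-anisylidene acetal formed by neighbouring-hydroxyl capture converges in step 29.

Step 29
Reactants: 47 macrocyclic 15,17,19-triol
Product: 48 target macrolide
Conditions: 48% aq. HF/MeCN (1:19), 0 °C → rt, dark; NaHCO3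
Reagents that add atoms: water, O
Why: One mildly acidic aqueous fluoride treatment hydrolyses both dimethyl ketals and the acetonide and cleaves the C13 silyl ether; no stereocentre is touched.

**Compound list**

1 | rac-2-(propan-2-yl)oxirane | CC(C)C1CO1 | starting material
2 | (2S)-2-(propan-2-yl)oxirane | CC(C)[C@H]1CO1 | intermediate
3 | 8-bromooct-1-ene | C=CCCCCCCBr | starting material
4 | oct-7-en-1-ylmagnesium bromide | C=CCCCCCC[Mg]Br | intermediate
5 | (3R)-2-methyldodec-11-en-3-ol | C=CCCCCCCC[C@H](C(C)C)O | intermediate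
6 | secondary ozonide of 5, (3R)-2-methyl-10-(1,2,4-trioxolan-3-yl)decan-3-ol (epimers at the trioxolane carbon) | C1OOC(O1)CCCCCCC[C@H](C(C)C)O | intermediate
7 | (9R)-9-hydroxy-10-methylundecanal | O=CCCCCCCC[C@H](C(C)C)O | intermediate
8 | propane-1,3-dithiol | SCCCS | starting material
9 | (3R)-10-(1,3-dithian-2-yl)-2-methyldecan-3-ol | C1CSC(SC1)CCCCCCC[C@H](C(C)C)O | intermediate
10 | 1,5-dichloropentane-2,4-dione | ClCC(=O)CC(=O)CCl | starting material
11 | (2S,4S)-1,5-dichloropentane-2,4-diol | ClC[C@@H](O)C[C@H](O)CCl | intermediate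
12 | (2S,4S)-1,2:4,5-diepoxypentane | C1[C@@H](O1)C[C@H]1CO1 | intermediate
13 | O,C2-dilithio derivative of 9 | [Li]C1(SCCCS1)CCCCCCC[C@H](C(C)C)O[Li] | intermediate
14 | (3R)-10-{2-[(2S)-2-hydroxy-3-[(2S)-oxiran-2-yl]propyl]-1,3-dithian-2-yl}-2-methyldecan-3-ol | C1[C@@H](O1)C[C@H](O)CC1(SCCCS1)CCCCCCC[C@H](C(C)C)O | intermediate
15 | (R)-epichlorohydrin, (2R)-2-(chloromethyl)oxirane | ClC[C@H]1CO1 | starting material
16 | isopropenylmagnesium bromide | CC(=C)[Mg]Br | starting material
17 | (2R)-1-chloro-4-methylpent-4-en-2-ol | C=C(C)C[C@@H](O)CCl | intermediate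
18 | (2R)-2-(2-methylprop-2-en-1-yl)oxirane | C=C(C)C[C@@H]1CO1 | intermediate
19 | 1,3-dithiane | C1CSCSC1 | starting material
20 | 2-lithio-1,3-dithiane | [Li]C1SCCCS1 | intermediate
21 | (2R)-1-(1,3-dithian-2-yl)-4-methylpent-4-en-2-ol | C=C(C)C[C@@H](O)CC1SCCCS1 | intermediate
22 | 2-[(2R)-2-[(4-methoxyphenyl)methoxy]-4-methylpent-4-en-1-yl]-1,3-dithiane | C=C(C)C[C@@H](OCc1ccc(OC)cc1)CC1SCCCS1 | intermediate
23 | 2-lithio derivative of 22 | C=C(C)C[C@@H](OCc1ccc(OC)cc1)CC1([Li])SCCCS1 | intermediate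
24 | C16–C35 triol: 1,3-dithianes at C21 and C27, O19 PMB ether, free OH at C23, C25, C35, isopropenyl terminus (19R,23S,25S,35R; 23,25-anti) | C=C(C)C[C@@H](OCc1ccc(OC)cc1)CC1(SCCCS1)C[C@@H](O)C[C@H](O)CC1(SCCCS1)CCCCCCC[C@H](C(C)C)O | intermediate
25 | 23,25-acetonide of 24 (free O35–H) | C=C(C)C[C@@H](OCc1ccc(OC)cc1)CC1(SCCCS1)C[C@@H](O2)C[C@H](OC2(C)C)CC1(SCCCS1)CCCCCCC[C@H](C(C)C)O | intermediate
26 | bis-dimethyl ketal: as 25 with C21 and C27 each carrying two methoxy groups in place of the dithianes | C=C(C)C[C@@H](OCc1ccc(OC)cc1)CC(OC)(OC)C[C@@H](O2)C[C@H](OC2(C)C)CC(OC)(OC)CCCCCCC[C@H](C(C)C)O | intermediate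
27 | C16–C35 methyl ketone: as 26 with the isopropenyl group replaced by acetyl (C17 ketone) | CC(=O)C[C@@H](OCc1ccc(OC)cc1)CC(OC)(OC)C[C@@H](O2)C[C@H](OC2(C)C)CC(OC)(OC)CCCCCCC[C@H](C(C)C)O | intermediate
28 | 2-(diethoxyphosphoryl)propanoic acid | CCOP(=O)(OCC)C(C)C(=O)O | starting material
29 | O35 2-(diethoxyphosphoryl)propanoate of 27 (epimers at the phosphonate carbon) | CC(=O)C[C@@H](OCc1ccc(OC)cc1)CC(OC)(OC)C[C@@H](O2)C[C@H](OC2(C)C)CC(OC)(OC)CCCCCCC[C@H](C(C)C)OC(=O)C(C)P(=O)(OCC)OCC | intermediate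
30 | ethyl (2E,4E)-hexa-2,4-dienoate (ethyl sorbate) | CCOC(=O)/C=C/C=C/C | starting material
31 | ethyl (2E,4E)-6-bromohexa-2,4-dienoate | CCOC(=O)/C=C/C=C/CBr | intermediate
32 | ethyl (2E,4E)-6-(diethoxyphosphoryl)hexa-2,4-dienoate | CCOC(=O)/C=C/C=C/CP(=O)(OCC)OCC | intermediate
33 | 3-[(tert-butyldimethylsilyl)oxy]propanal | O=CCCO[Si](C)(C)C(C)(C)C | starting material
34 | (3S)-1-[(tert-butyldimethylsilyl)oxy]hex-5-en-3-ol | C=CC[C@H](O)CCO[Si](C)(C)C(C)(C)C | intermediate
35 | (4S)-4,6-bis[(tert-butyldimethylsilyl)oxy]hex-1-ene | C=CC[C@H](O[Si](C)(C)C(C)(C)C)CCO[Si](C)(C)C(C)(C)C | intermediate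
36 | (E)-but-2-enal (crotonaldehyde) | C/C=C/C=O | starting material
37 | (2E,5S)-5,7-bis[(tert-butyldimethylsilyl)oxy]hept-2-enal | O=C/C=C/C[C@H](O[Si](C)(C)C(C)(C)C)CCO[Si](C)(C)C(C)(C)C | intermediate
38 | ethyl (2E,4E,6E,8E,11S)-11,13-bis[(tert-butyldimethylsilyl)oxy]trideca-2,4,6,8-tetraenoate | CCOC(=O)/C=C/C=C/C=C/C=C/C[C@H](O[Si](C)(C)C(C)(C)C)CCO[Si](C)(C)C(C)(C)C | intermediate
39 | ethyl (2E,4E,6E,8E,11S)-11-[(tert-butyldimethylsilyl)oxy]-13-hydroxytrideca-2,4,6,8-tetraenoate | CCOC(=O)/C=C/C=C/C=C/C=C/C[C@H](O[Si](C)(C)C(C)(C)C)CCO | intermediate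
40 | (2E,4E,6E,8E,11S)-11-[(tert-butyldimethylsilyl)oxy]trideca-2,4,6,8-tetraene-1,13-diol | OC/C=C/C=C/C=C/C=C/C[C@H](O[Si](C)(C)C(C)(C)C)CCO | intermediate
41 | (2E,4E,6E,8E,11S)-11-[(tert-butyldimethylsilyl)oxy]-13-hydroxytrideca-2,4,6,8-tetraenal | O=C/C=C/C=C/C=C/C=C/C[C@H](O[Si](C)(C)C(C)(C)C)CCO | intermediate
42 | seco hydroxy ketone: (2E,4E,6E,8E,10E)-2-methyl-pentaenoate of O35, O13 TBS ether, free O15–H, C17 methyl ketone, O19 PMB ether, C21/C27 dimethyl ketals, 23,25-acetonide (13S,19R,23S,25S,35R) | CC(=O)C[C@@H](OCc1ccc(OC)cc1)CC(OC)(OC)C[C@@H](O2)C[C@H](OC2(C)C)CC(OC)(OC)CCCCCCC[C@H](C(C)C)OC(=O)/C(C)=C/C=C/C=C/C=C/C=C/C[C@H](O[Si](C)(C)C(C)(C)C)CCO | intermediate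
43 | seco keto aldehyde: as 42 with C15 as aldehyde | CC(=O)C[C@@H](OCc1ccc(OC)cc1)CC(OC)(OC)C[C@@H](O2)C[C@H](OC2(C)C)CC(OC)(OC)CCCCCCC[C@H](C(C)C)OC(=O)/C(C)=C/C=C/C=C/C=C/C=C/C[C@H](O[Si](C)(C)C(C)(C)C)CC=O | intermediate
44 | enol dicyclohexylborinate of 43 (C16=C17, O17–B) | C=C(OB(C1CCCCC1)C1CCCCC1)C[C@@H](OCc1ccc(OC)cc1)CC(OC)(OC)C[C@@H](O2)C[C@H](OC2(C)C)CC(OC)(OC)CCCCCCC[C@H](C(C)C)OC(=O)/C(C)=C/C=C/C=C/C=C/C=C/C[C@H](O[Si](C)(C)C(C)(C)C)CC=O | intermediate
45 | macrocyclic boron aldolate: 36-membered lactone, O15–B(c-C6H11)2, C17 ketone, C15 1,5-anti to C19 | C\C1=C/C=C/C=C/C=C/C=C/C[C@H](O[Si](C)(C)C(C)(C)C)C[C@H](OB(C2CCCCC2)C2CCCCC2)CC(=O)C[C@@H](OCc2ccc(OC)cc2)CC(OC)(OC)C[C@@H](O2)C[C@H](OC2(C)C)CC(OC)(OC)CCCCCCC[C@H](C(C)C)OC1=O | intermediate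
46 | macrocyclic 15,17-syn-diol: O13 TBS, O19 PMB, C21/C27 dimethyl ketals, 23,25-acetonide; all centres with the spatial arrangement of the target | C\C1=C/C=C/C=C/C=C/C=C/C[C@H](O[Si](C)(C)C(C)(C)C)C[C@H](O)C[C@H](O)C[C@@H](OCc2ccc(OC)cc2)CC(OC)(OC)C[C@@H](O2)C[C@H](OC2(C)C)CC(OC)(OC)CCCCCCC[C@H](C(C)C)OC1=O | intermediate
47 | macrocyclic 15,17,19-triol: as 46 with free O19–H | C\C1=C/C=C/C=C/C=C/C=C/C[C@H](O[Si](C)(C)C(C)(C)C)C[C@H](O)C[C@H](O)C[C@@H](O)CC(OC)(OC)C[C@@H](O2)C[C@H](OC2(C)C)CC(OC)(OC)CCCCCCC[C@H](C(C)C)OC1=O | intermediate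
48 | (3E,5E,7E,9E,11E,14S,16S,18S,20R,24S,26S,36R)-14,16,18,20,24,26-hexahydroxy-3-methyl-36-(propan-2-yl)-1-oxacyclohexatriaconta-3,5,7,9,11-pentaene-2,22,28-trione | C\C1=C/C=C/C=C/C=C/C=C/C[C@H](O)C[C@H](O)C[C@H](O)C[C@@H](O)CC(=O)C[C@@H](O)C[C@H](O)CC(=O)CCCCCCC[C@H](C(C)C)OC1=O | target

**Summary**

Total step count: 29. Longest linear sequence: 15 steps (steps 1–4, 7, 11–15, 25–29).

Steps most likely to fail:

1. Step 27. Intermolecular aldol oligomerisation may outrun ring closure, the 1,5-anti facial preference may erode in the macrocyclic transition state, and the boron Lewis acid may ionise a dimethyl ketal. The fallback sets out from 29 and 41 and comes back at 46; it makes the C15–C16 bond between the two fragments and closes the ring at C2=C3 instead. Alcohol 41 is oxidised with Dess–Martin periodinane to (2E,4E,6E,8E,11S)-11-[(tert-butyldimethylsilyl)oxy]trideca-2,4,6,8-tetraenedial F1. The enol dicyclohexylborinate of ketone 29 (Cy2BCl, Et3N, Et2O, −78 °C) is added to the saturated C15 aldehyde of F1, which is far more electrophilic than the tetraenal terminus. The same 1,5-anti control should give the open-chain 15-hydroxy-17-ketone phosphonate aldehyde F2. Intramolecular Horner–Wadsworth–Emmons olefination (LiCl, i-Pr2NEt, MeCN, high dilution) closes the lactone ring to the macrocyclic 15-hydroxy-17-ketone F3, and Narasaka–Prasad reduction (Et2BOMe, NaBH4, THF/MeOH, −78 °C) gives 46.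

2. Step 28. Oxidation of, or cycloaddition to, the pentaene by the quinone may compete with benzylic oxidation. The fallback sets out from 46 and comes back at 47; it cleaves the ether without any oxidant, by Lewis-acid activation and capture of the benzyl cation by a soft nucleophile (MgBr2·OEt2, Me2S, CH2Cl2, rt). It makes no new compound (F0), and partial ketal loss under these conditions would be harmless because step 29 removes those groups.

3. Step 13. Over-oxidation of the anisyl ring or the alkene, or acid-induced loss of the acetonide, may accompany the twofold ketal exchange. The fallback sets out from 25 and comes back at 26; it separates unmasking from ketalisation. Alkylative hydrolysis of both dithianes (MeI, CaCO3, MeCN/H2O, 40 °C) gives the acetonide-protected 21,27-diketone F4, and HC(OMe)3, MeOH, PPTS (cat.) with 2,2-dimethoxypropane as co-solvent then gives 26.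

Further compounds
F1 | step 27 | (2E,4E,6E,8E,11S)-11-[(tert-butyldimethylsilyl)oxy]trideca-2,4,6,8-tetraenedial | O=C/C=C/C=C/C=C/C=C/C[C@H](O[Si](C)(C)C(C)(C)C)CC=O
F2 | step 27 | open-chain 15-hydroxy-17-ketone with C3 aldehyde and O35 phosphonopropanoate (aldol adduct of 29 and F1) | O=C/C=C/C=C/C=C/C=C/C[C@H](O[Si](C)(C)C(C)(C)C)C[C@H](O)CC(=O)C[C@@H](OCc1ccc(OC)cc1)CC(OC)(OC)C[C@@H](O2)C[C@H](OC2(C)C)CC(OC)(OC)CCCCCCC[C@H](C(C)C)OC(=O)C(C)P(=O)(OCC)OCC
F3 | step 27 | macrocyclic 15-hydroxy-17-ketone (O13 TBS, O19 PMB, C21/C27 dimethyl ketals, 23,25-acetonide) | C\C1=C/C=C/C=C/C=C/C=C/C[C@H](O[Si](C)(C)C(C)(C)C)C[C@H](O)CC(=O)C[C@@H](OCc2ccc(OC)cc2)CC(OC)(OC)C[C@@H](O2)C[C@H](OC2(C)C)CC(OC)(OC)CCCCCCC[C@H](C(C)C)OC1=O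
F0 | step 28 | none | none
F4 | step 13 | 21,27-diketone of the C16–C35 chain (O19 PMB, 23,25-acetonide, isopropenyl terminus, free O35–H) | C=C(C)C[C@@H](OCc1ccc(OC)cc1)CC(=O)C[C@@H](O2)C[C@H](OC2(C)C)CC(=O)CCCCCCC[C@H](C(C)C)O
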